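Saturday's flask ended with less target than Wednesday's, 67.4% against 78.6%, and the charges differed in c(second nucleophile), 1.1 M against 0.28 M.

in all of them: starting material 0.11 M; gas 15 mM (held)
- Wednesday's: second nucleophile 0.28 M; run made earlier
- Saturday's: second nucleophile 1.1 M; run made earlier
- violet: second nucleophile 0.550 M; time 3.0 d
- amber: second nucleophile 0.550 M; time 4.0 d

| run | time / d | target / % | starting material / % |
|---|---|---|---|
| Wednesday's | 0.208 | 14.4 | 75.0 |
| Wednesday's | 0.333 | 24.2 | 61.7 |
| Wednesday's | 0.625 | 42.9 | 37.8 |
| Wednesday's | 1.25 | 68.7 | 9.9 |
| Wednesday's | 2.50 | 78.6 | 0.1 |
| Saturday's | 0.208 | 14.3 | 70.8 |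
| Saturday's | 0.333 | 23.1 | 56.2 |
| Saturday's | 0.625 | 41.4 | 31.3 |
| Saturday's | 1.25 | 62.8 | 5.5 |
| Saturday's | 2.50 | 67.4 | 0.5 |

(each reading ± 0.3 percentage points)

- at the start none of the gas is in solution

1. which of the two there is more of at the end, violet (other capture product / target)
2. which of the two there is more of at the end, amber (other capture product / target)
3. final target, as a percentage of the starting material charged, in violet
4. final target, as a percentage of the starting material charged, in amber

At the last reading, 2.50 d, starting material stood at 0.1% on Wednesday and 0.5% on Saturday. So I took violet at 3.0 d and amber at 4.0 d as end readings, and because those two flasks share one charge, I looked for one number. But target and starting material together did not make up the charge. I called the missing part the gap (the deficit in the mass balance): 21.3% on Wednesday and 32.1% on Saturday.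

I drew a straight line of gap against c(second nucleophile) through these two runs, though two points cannot test its straightness. At 0.550 M this gap line gave 24.9%, so my target was 75.1%. Carried back to zero charge, the line stood at 17.6%, so I expected other capture product to be less than the whole gap.

The forecast took the new charge as “the geometric mean of the two charges”. It named target for violet and target for amber, and gave 73.6% (71.5% to 75.5%) for violet and 73.4% (70.5% to 75.5%) for amber. My figure was higher than its violet value.

The flask ran by these steps:

    2 starting material → self-condensation product (k = 2.60 × 10⁻⁵ L mol⁻¹ s⁻¹)
    first nucleophile + intermediate → target (k = 0.310 L mol⁻¹ s⁻¹)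
    gas ⇌ first nucleophile, rate k3*(csat - [first nucleophile]) (kL = 9.60 × 10⁻⁵ s⁻¹)
    second nucleophile + intermediate → other capture product (k = 4.50 × 10⁻⁴ L mol⁻¹ s⁻¹)
    starting material ⇌ intermediate (K = 0.00910, k = 0.00140 s⁻¹)

Violet and amber each gave 74.3% target, more than the 10.4% other capture product in each, and a gap of 25.7% against my 24.9%. In violet that gap held 10.4% other capture product and 15.3% self-condensation product, beside the line's 7.3 percentage points above its foot of 17.6%. The line's 24.9% was drawn for end readings, so it is not tested by amber's recipe read earlier, at 25 h, which showed 61.2% target with 14% starting material still there and a gap of 24.8%.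

Readings and results are simulated with made-up constants; noise was put on by code.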